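**The constants.** I read a rate level, a slowing constant and a delay per unit of scavenger over initiator from the summer and midnight runs, flasks where initiator starts chains on free monomer and radical scavenger holds them off.

| flask | free monomer | initiator | radical scavenger | remark | time |
|---|---|---|---|---|---|
| midnight | 0.010 M | 44 µM | 15 µM | run made earlier |  |
| summer | 0.010 M | 630 µM | 15 µM | run made earlier |  |
| dusk | 0.010 M | 100 µM | 9.9 µM | run made earlier |  |
| blue | 0.010 M | 150 µM | 5.0 µM |  | 15 h |
| violet | 0.010 M | 400 µM | 15 µM |  | 15 h |
| amber | 0.010 M | 100 µM | 15 µM |  | 15 h |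
| ochre | 0.020 M | 30 µM | 30 µM |  | 15 h |
| grey | 0.030 M | 200 µM | 15 µM |  | 15 h |

| run | time / h | monomer in chains / % | free monomer / % |
|---|---|---|---|
| midnight | 0.667 | 0 | 98.7 |
| midnight | 1.00 | 0.7 | 97.9 |
| midnight | 1.33 | 0 | 100.6 |
| midnight | 2.00 | 0.8 | 98.1 |
| midnight | 3.00 | 10.1 | 91.9 |
| midnight | 5.00 | 21.0 | 77.8 |
| midnight | 8.00 | 35.3 | 62.4 |
| summer | 0.417 | 11.2 | 90.8 |
| summer | 1.00 | 27.7 | 73.2 |
| summer | 2.00 | 47.3 | 53.5 |
| summer | 3.00 | 63.9 | 35.4 |
| summer | 5.00 | 79.6 | 19.8 |
| summer | 6.00 | 85.8 | 14.2 |
| summer | 8.00 | 91.1 | 6.9 |
| dusk | 1.50 | 15.1 | 87.6 |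
| dusk | 3.00 | 27.7 | 73.0 |
| dusk | 5.00 | 44.3 | 56.9 |
| dusk | 6.00 | 47.0 | 52.6 |
| dusk | 8.00 | 56.2 | 43.7 |

(readings scatter by 1 percentage point)

- the numbers in the tables scatter by 1 percentage point (one standard deviation)

* ranking by amount of monomer in chains, in percent of the free monomer charged, from high to low, at 15 h (blue / violet / amber / ochre / grey)
* the amount of monomer in chains, in percent of the free monomer charged of the flask you put first, at 15 h
* the amount of monomer in chains, in percent of the free monomer charged of the flask you put last, at 15 h

**The slowing.** Summer's free fraction fell with a logarithmic rate of 0.346 /h up to 3.00 h, and midnight's with 0.0774 /h from 3.00 h to 8.00 h. I took the rate to go as the root of the initiator charge, but the two rates differ by more than that root gives. Spread over the time between the two windows, the excess reads as a slowing constant of 0.0417 /h, so initiator falls at twice that.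

**The delay.** Midnight's line, run back, starts at 1.91 h, which is 5.60 h per unit of scavenger over initiator. Ochre's charges stand at 1.00, so my first answer was 5.60 h. Initiator sinks meanwhile, so I put that answer back and got 7.07 h. Once more gave 7.52 h, the hold-off time (induction period).

**Ochre's rate.** Taking the rate as first order in free monomer, an untested assumption, ochre's rate starts at 0.0804 /h. Slowing has cut it by a factor 0.731 when chains begin and by 0.535 at 15 h. The accumulated logarithm is 0.378, which puts 0.315 of the charge in chains. The same reckoning gave violet 0.960. I ranked the flasks by initiator charge: violet, grey, blue, amber, ochre.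

**The result.** The forecast said violet > grey > blue > amber > ochre, with 96.5 % and 37 %, higher than mine for ochre, and it wrote “I assume first-order kinetics in monomer”. The flasks gave violet > grey > blue > amber > ochre, with 96.1 % and 30.3 %.

    free monomer + initiating radical → growing radical + monomer in chains (k = 64000 /M/s)
    initiator → 2 initiating radical (k = 0.100 /h)
    growing radical + radical scavenger → ended chains (k = 1.70 × 10⁷ /M/s)
    free monomer + growing radical → monomer in chains + growing radical, rate k4*[growing radical]*[free monomer] (k = 5.80 × 10⁶ /M/h)
    2 growing radical → dead chain (k = 4.80 × 10⁶ /M/s)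
    2 free monomer → homo dimer (k = 0.00220 /M/h)

Ochre's hold-off of 7.52 h stands beside an initiator half-life of 6.9 h, a ratio of 1.09. Its chain making had 10 % of its turnover behind it at 7.50 h and reached half at 10.2 h, later than my hold-off.

**Second flask.** With scavenger raised to 5.1 × 10⁻⁵ M, ochre's neighbour gives rounds of 9.52 h, 14.2 h and 17.2 h, past the reading at 15.0 h. It holds 0.256 % in chains, with 8.6 % of its scavenger left.

The earlier runs and the new flask are simulated from invented constants; the scatter is artificial.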